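**Retrosynthetic overview**
1. The hydroperoxy enone comes from a Schenck ene reaction of a prenyl ketone; the C8–C9 bond comes from α-prenylation of an α-epoxy aldehyde, then oxidation.
2. Both oxiranes (ring C3–C4 and side-chain C7–C14) come from one double Sharpless-type epoxidation of a bis-allylic diol: the ring C2–OH delivers the ring epoxide, D-(−)-tartrate sets C7.
3. The diol comes from Luche reduction and SeO2 allylic hydroxylation of trans-6-(isovaleryloxy)carvone, made from (R)-carvone and isovaleric acid.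
4. Ring order: the cyclohexane and the C6 stereocentre come intact from (R)-carvone; the two oxirane rings are closed together in step 4; no ring is formed afterwards.

Assumption: the target is taken as (1S,3S,4S,6R,7S) exactly as the SMILES is written; numbering is C1 (ester carbon), C2 (ring ketone), C3/C4 (ring oxirane), C5, C6 (side-chain carbon), C7 (quaternary oxirane carbon), C14 (its CH2), C8–C11 (enone chain).

**Step 1**
Reactants: 1 (R)-(−)-carvone and 2 isovaleric acid (3-methylbutanoic acid)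
Product: 3 (1S,6S)-3-methyl-2-oxo-6-(prop-1-en-2-yl)cyclohex-3-en-1-yl 3-methylbutanoate
Conditions: Mn(OAc)3·2H2O (3 equiv), 2 (10 equiv), benzene, reflux (Dean–Stark), 12 h
Reagents that add atoms: none
Why: Trivalent-manganese α'-acyloxylation of an enone (carboxylate exchange on manganese, manganese enolate, acyloxy transfer) forms the C–O bond anti to the neighbouring isopropenyl group, so the trans (1S) ester is the major isomer, separable from the minor cis epimer.

**Step 2**
Reactants: 3 (1S,6S)-3-methyl-2-oxo-6-(prop-1-en-2-yl)cyclohex-3-en-1-yl 3-methylbutanoate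
Product: 4 (1S,6S)-6-(3-hydroxyprop-1-en-2-yl)-3-methyl-2-oxocyclohex-3-en-1-yl 3-methylbutanoate
Conditions: SeO2 (0.3 equiv), t-BuOOH (3 equiv), CH2Cl2, rt, 36 h
Reagents that add atoms: tert-butyl hydroperoxide, CC(C)(C)OO (terminal oxygen source, relayed through SeO2)
Why: Sharpless–Umbreit catalytic SeO2 allylic hydroxylation (ene reaction then [2,3]-sigmatropic shift) acts only on the electron-rich 1,1-disubstituted alkene and at its methyl group rather than the hindered, acyloxy-flanked ring methine, the enone alkene being inert; no stereocentre is formed.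

**Step 3**
Reactants: 4 (1S,6S)-6-(3-hydroxyprop-1-en-2-yl)-3-methyl-2-oxocyclohex-3-en-1-yl 3-methylbutanoate
Product: 5 (1S,2S,6S)-2-hydroxy-6-(3-hydroxyprop-1-en-2-yl)-3-methylcyclohex-3-en-1-yl 3-methylbutanoate
Conditions: NaBH4 (1.1 equiv), CeCl3·7H2O (1.1 equiv), MeOH, −78 °C, 30 min
Reagents that add atoms: none
Why: Luche 1,2-reduction delivers hydride axially from the face opposite the C6 side chain (as in carvone to cis-carveol), giving the equatorial C2 alcohol (2S), cis to the side chain and trans to the ester, cold enough to avoid acyl migration.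

**Step 4**
Reactants: 5 (1S,2S,6S)-2-hydroxy-6-(3-hydroxyprop-1-en-2-yl)-3-methylcyclohex-3-en-1-yl 3-methylbutanoate
Product: 7 (1S,2R,3R,4S,6R)-3,4-epoxy-2-hydroxy-6-[(2R)-2-(hydroxymethyl)oxiran-2-yl]-3-methylcyclohexyl 3-methylbutanoate, via side-chain mono-epoxide 6 (not isolated)
Conditions: Ti(OiPr)4 (0.3 equiv), D-(−)-DIPT (0.4 equiv), t-BuOOH (4 equiv, in decane), 4 Å MS, CH2Cl2, −20 °C, 36 h
Reagents that add atoms: tert-butyl hydroperoxide, CC(C)(C)OO
Why: Sharpless–Katsuki epoxidation applied twice in one flask: the 2-substituted primary allylic alcohol is epoxidized under tartrate control (D-(−)-tartrate gives the (R)-2-(hydroxymethyl)oxirane, which is 7S of the target once C8 is a carbonyl), and the ring allylic alcohol then receives oxygen from titanium bound to its own hydroxyl, syn to C2–OH and cis to the side chain, a face that D-(−)-tartrate also favours for this carbinol.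

**Step 5**
Reactants: 7 (1S,2R,3R,4S,6R)-3,4-epoxy-2-hydroxy-6-[(2R)-2-(hydroxymethyl)oxiran-2-yl]-3-methylcyclohexyl 3-methylbutanoate
Product: 9 (1S,3S,4S,6R)-3,4-epoxy-6-[(2S)-2-formyloxiran-2-yl]-3-methyl-2-oxocyclohexyl 3-methylbutanoate, via hydroxy aldehyde 8 (not isolated)
Conditions: Dess–Martin periodinane (3 equiv), pyridine, CH2Cl2, 0 °C to rt
Reagents that add atoms: none
Why: Dess–Martin oxidation of both carbinols under buffered conditions gives the non-enolizable α-epoxy aldehyde and the ring epoxy ketone; no stereocentre is formed and the temporary C2 carbinol centre is removed.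

**Step 6**
Reactants: 9 (1S,3S,4S,6R)-3,4-epoxy-6-[(2S)-2-formyloxiran-2-yl]-3-methyl-2-oxocyclohexyl 3-methylbutanoate and 10 prenyl chloride (1-chloro-3-methylbut-2-ene)
Product: 12 (1S,3S,4S,6R)-3,4-epoxy-6-[(2S)-2-(1-hydroxy-4-methylpent-3-en-1-yl)oxiran-2-yl]-3-methyl-2-oxocyclohexyl 3-methylbutanoate (both carbinol epimers), via prenylbarium chloride 11 (not isolated)
Conditions: Li, biphenyl, BaI2, THF, rt; 10 (1.1 equiv), −78 °C; then 9, −78 °C, 15 min; aq NH4Cl, −78 °C
Reagents that add atoms: none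
Why: Barbier–Grignard-type carbonyl addition of an allylic barium reagent, which bonds through its unsubstituted (α) terminus and, at −78 °C with about one equivalent, attacks the aldehyde much faster than the hindered ring ketone, the ester or the oxiranes; the new C8 carbinol centre forms as a mixture, which does not matter because it is oxidized in step 7.

**Step 7**
Reactants: 12 (1S,3S,4S,6R)-3,4-epoxy-6-[(2S)-2-(1-hydroxy-4-methylpent-3-en-1-yl)oxiran-2-yl]-3-methyl-2-oxocyclohexyl 3-methylbutanoate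
Product: 13 (1S,3S,4S,6R)-3,4-epoxy-3-methyl-6-[(2S)-2-(4-methylpent-3-enoyl)oxiran-2-yl]-2-oxocyclohexyl 3-methylbutanoate
Conditions: Dess–Martin periodinane (1.5 equiv), pyridine, CH2Cl2, 0 °C, 30 min; used crude
Reagents that add atoms: none
Why: Dess–Martin oxidation gives the β,γ-unsaturated ketone without a base that would move the alkene into conjugation; the C8 stereocentre disappears.

**Step 8**
Reactants: 13 (1S,3S,4S,6R)-3,4-epoxy-3-methyl-6-[(2S)-2-(4-methylpent-3-enoyl)oxiran-2-yl]-2-oxocyclohexyl 3-methylbutanoate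
Product: 14 (1S,3S,4S,6R)-3,4-epoxy-6-{(2S)-2-[(2E)-4-hydroperoxy-4-methylpent-2-enoyl]oxiran-2-yl}-3-methyl-2-oxocyclohexyl 3-methylbutanoate
Conditions: O2, tetraphenylporphyrin (1 mol %), visible light, CH2Cl2, −20 °C
Reagents that add atoms: dioxygen (as singlet oxygen), O=O
Why: Schenck ene reaction of singlet oxygen with the trisubstituted alkene of a β,γ-unsaturated ketone abstracts the activated C9 hydrogen on the more substituted side and binds oxygen at C11, giving the conjugated (E)-γ-hydroperoxy enone, while the electron-poor epoxy ketones and the ester do not react; no stereocentre is formed.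

**Compound list**
1 | (R)-(−)-carvone | CC1=CC[C@H](CC1=O)C(C)=C | starting material
2 | isovaleric acid (3-methylbutanoic acid) | CC(C)CC(=O)O | starting material
3 | (1S,6S)-3-methyl-2-oxo-6-(prop-1-en-2-yl)cyclohex-3-en-1-yl 3-methylbutanoate | CC(C)CC(=O)O[C@@H]1C(=O)C(C)=CC[C@H]1C(C)=C | intermediate
4 | (1S,6S)-6-(3-hydroxyprop-1-en-2-yl)-3-methyl-2-oxocyclohex-3-en-1-yl 3-methylbutanoate | CC(C)CC(=O)O[C@@H]1C(=O)C(C)=CC[C@H]1C(=C)CO | intermediate
5 | (1S,2S,6S)-2-hydroxy-6-(3-hydroxyprop-1-en-2-yl)-3-methylcyclohex-3-en-1-yl 3-methylbutanoate | CC(C)CC(=O)O[C@@H]1[C@@H](O)C(C)=CC[C@H]1C(=C)CO | intermediate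
6 | (1S,2S,6R)-2-hydroxy-6-[(2R)-2-(hydroxymethyl)oxiran-2-yl]-3-methylcyclohex-3-en-1-yl 3-methylbutanoate | CC(C)CC(=O)O[C@@H]1[C@@H](O)C(C)=CC[C@H]1[C@@]1(CO)CO1 | intermediate (not isolated)
7 | (1S,2R,3R,4S,6R)-3,4-epoxy-2-hydroxy-6-[(2R)-2-(hydroxymethyl)oxiran-2-yl]-3-methylcyclohexyl 3-methylbutanoate | CC(C)CC(=O)O[C@@H]1[C@@H](O)[C@@]2(C)O[C@H]2C[C@H]1[C@@]1(CO)CO1 | intermediate
8 | (1S,2R,3R,4S,6R)-3,4-epoxy-6-[(2S)-2-formyloxiran-2-yl]-2-hydroxy-3-methylcyclohexyl 3-methylbutanoate | CC(C)CC(=O)O[C@@H]1[C@@H](O)[C@@]2(C)O[C@H]2C[C@H]1[C@@]1(C=O)CO1 | intermediate (not isolated)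
9 | (1S,3S,4S,6R)-3,4-epoxy-6-[(2S)-2-formyloxiran-2-yl]-3-methyl-2-oxocyclohexyl 3-methylbutanoate | CC(C)CC(=O)O[C@@H]1C(=O)[C@@]2(C)O[C@H]2C[C@H]1[C@@]1(C=O)CO1 | intermediate
10 | prenyl chloride (1-chloro-3-methylbut-2-ene) | CC(C)=CCCl | starting material
11 | prenylbarium chloride | CC(C)=CC[Ba]Cl | intermediate (not isolated)
12 | (1S,3S,4S,6R)-3,4-epoxy-6-[(2S)-2-(1-hydroxy-4-methylpent-3-en-1-yl)oxiran-2-yl]-3-methyl-2-oxocyclohexyl 3-methylbutanoate (carbinol epimers) | CC(C)CC(=O)O[C@@H]1C(=O)[C@@]2(C)O[C@H]2C[C@H]1[C@@]1(C(O)CC=C(C)C)CO1 | intermediate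
13 | (1S,3S,4S,6R)-3,4-epoxy-3-methyl-6-[(2S)-2-(4-methylpent-3-enoyl)oxiran-2-yl]-2-oxocyclohexyl 3-methylbutanoate | CC(C)CC(=O)O[C@@H]1C(=O)[C@@]2(C)O[C@H]2C[C@H]1[C@@]1(C(=O)CC=C(C)C)CO1 | intermediate
14 | (1S,3S,4S,6R)-3,4-epoxy-6-{(2S)-2-[(2E)-4-hydroperoxy-4-methylpent-2-enoyl]oxiran-2-yl}-3-methyl-2-oxocyclohexyl 3-methylbutanoate | CC(C)CC(=O)O[C@@H]1C(=O)[C@@]2(C)O[C@H]2C[C@H]1[C@@]1(C(=O)/C=C/C(C)(C)OO)CO1 | target

**Totals**
Total steps: 8. Longest linear sequence: 8 (from (R)-carvone).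

**Steps most likely to fail, with fallbacks**

Step 2. SeO2 may attack the ring methine next to the isopropenyl group or over-oxidize to the enal. The fallback replaces oxo-transfer by an ene-type chlorination and sets out from 3: Ca(OCl)2 with solid CO2 in CH2Cl2/H2O gives the allylic chloride (1S,6S)-6-(3-chloroprop-1-en-2-yl)-3-methyl-2-oxocyclohex-3-en-1-yl 3-methylbutanoate F1. Sodium formate (Bu4NBr, DMF, rt) then gives the allylic formate (1S,6S)-6-[3-(formyloxy)prop-1-en-2-yl]-3-methyl-2-oxocyclohex-3-en-1-yl 3-methylbutanoate F2. The formate alone is cleaved with NaHCO3 in MeOH at 0 °C, and the route is rejoined at 4.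

Step 4. The ring allylic alcohol may react sluggishly with the titanium tartrate, and the C1 ester next to a titanium alkoxide may migrate. The fallback makes the two oxiranes in separate operations and sets out from 4: Sharpless epoxidation (Ti(OiPr)4, D-(−)-DIPT, t-BuOOH, −20 °C) while the ring is still an inert enone gives the epoxy alcohol (1S,6R)-6-[(2R)-2-(hydroxymethyl)oxiran-2-yl]-3-methyl-2-oxocyclohex-3-en-1-yl 3-methylbutanoate F3. Luche reduction then gives 6, now isolated, and VO(acac)2/t-BuOOH epoxidizes the ring alkene syn to the C2 hydroxyl, rejoining the route at 7.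

Step 6. The organobarium may also attack the ring ketone, deprotonate C1, or give some γ-adduct. The fallback uses a neutral, aldehyde-only allylation followed by olefin exchange and sets out from 9: allylboronic acid pinacol ester (CH2Cl2, rt) gives the homoallylic alcohol (1S,3S,4S,6R)-3,4-epoxy-6-[(2S)-2-(1-hydroxybut-3-en-1-yl)oxiran-2-yl]-3-methyl-2-oxocyclohexyl 3-methylbutanoate F4. Cross-metathesis with excess 2-methyl-2-butene (second-generation Grubbs catalyst, 40 °C) converts the terminal alkene into the prenyl group, rejoining the route at 12, at the cost of one extra step.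

**Further compounds**
F1 | step 2 | (1S,6S)-6-(3-chloroprop-1-en-2-yl)-3-methyl-2-oxocyclohex-3-en-1-yl 3-methylbutanoate | CC(C)CC(=O)O[C@@H]1C(=O)C(C)=CC[C@H]1C(=C)CCl
F2 | step 2 | (1S,6S)-6-[3-(formyloxy)prop-1-en-2-yl]-3-methyl-2-oxocyclohex-3-en-1-yl 3-methylbutanoate | CC(C)CC(=O)O[C@@H]1C(=O)C(C)=CC[C@H]1C(=C)COC=O
F3 | step 4 | (1S,6R)-6-[(2R)-2-(hydroxymethyl)oxiran-2-yl]-3-methyl-2-oxocyclohex-3-en-1-yl 3-methylbutanoate | CC(C)CC(=O)O[C@@H]1C(=O)C(C)=CC[C@H]1[C@@]1(CO)CO1
F4 | step 6 | (1S,3S,4S,6R)-3,4-epoxy-6-[(2S)-2-(1-hydroxybut-3-en-1-yl)oxiran-2-yl]-3-methyl-2-oxocyclohexyl 3-methylbutanoate (carbinol epimers) | CC(C)CC(=O)O[C@@H]1C(=O)[C@@]2(C)O[C@H]2C[C@H]1[C@@]1(C(O)CC=C)CO1
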